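The cyclohexene ring is cut into two three-carbon halves, at its C=C bond (ring CH=C–CO2H) and at the bond between the ring CH2 and the spiro carbon. Both bonds form in one flask: the sodium malonate of an α-formyl alkylmalonate opens a chiral 2-methylcyclopropylphosphonium salt at its CH2 group, and the ylide so released closes onto the aldehyde (homoconjugate addition, then intramolecular Wittig). The step exploits the 1,3-relation of spiro carbon and olefinic CH across the chain-bearing ring CH, with the alkene carboxyl as ylide anchor. The spiro carbon enters as a malonate carbon; its oxygen, the tetronate and the 13-membered carbocycle follow by hydroxylation, acylketene lactonisation and Dieckmann closure.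

Key step: step 11

Remark: the 3-acyltetronic acid is drawn as one exocyclic enol tautomer (the tautomers interconvert) and its enone C=C is ring-cis (Z); (4R)-4-methyloxolan-2-one and (R)-citronellal are taken as purchasable.

Step 1
Reactants: 1 (R)-citronellal
Product: 2 (4R)-4,8-dimethylnona-1,7-diene
Conditions: Ph3PCH3Br, KOtBu, THF, 0 °C to 23 °C
Reagents that add atoms: methyltriphenylphosphonium bromide, C[P+](c1ccccc1)(c1ccccc1)c1ccccc1.[Br-]
Why: Wittig methylenation of the aldehyde with the non-stabilised ylide; the stereocentre is β to the carbonyl and cannot epimerise.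

Step 2
Reactants: 2 (4R)-4,8-dimethylnona-1,7-diene
Product: 4 (2R,4R)-2,4,8-trimethylnon-7-en-1-ol, via alkyl(dimethyl)alumane 3 (not isolated)
Conditions: Me3Al, (−)-bis(1-neomenthylindenyl)zirconium dichloride (3 mol %), methylaluminoxane, CH2Cl2, 0 °C to 23 °C; then O2, 0 °C
Reagents that add atoms: trimethylaluminium, C[Al](C)C; oxygen, O=O
Why: Zirconium-catalysed asymmetric carboalumination (ZACA reaction) adds methyl and aluminium across the terminal alkene only, the chiral zirconocene choosing the alkene face so that the new C2 centre should be R (syn to the C4 methyl), and oxygen then turns C–Al into C–OH with retention.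

Step 3
Reactants: 4 (2R,4R)-2,4,8-trimethylnon-7-en-1-ol
Product: 5 (2R,4R)-2,4,8-trimethylnon-7-enal
Conditions: Dess–Martin periodinane, NaHCO3, CH2Cl2, 0 °C
Reagents that add atoms: none
Why: Buffered Dess–Martin oxidation of the primary alcohol should give the α-branched aldehyde without epimerisation.

Step 4
Reactants: 5 (2R,4R)-2,4,8-trimethylnon-7-enal
Product: 6 (2Z,4R,6R)-2-iodo-4,6,10-trimethylundeca-2,9-diene
Conditions: EtPPh3Br, n-BuLi, THF, 23 °C; I2, −78 °C; NaHMDS, −20 °C; then 5, −78 °C
Reagents that add atoms: ethyltriphenylphosphonium bromide, CC[P+](c1ccccc1)(c1ccccc1)c1ccccc1.[Br-]; iodine, II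
Why: Stork–Zhao iodo-olefination; the α-iodo ylide adds under kinetic control so that iodine and the alkyl chain should end cis, which fixes the later ring-cis geometry of the enone.

Step 5
Reactants: 6 (2Z,4R,6R)-2-iodo-4,6,10-trimethylundeca-2,9-diene; 7 (2E)-but-2-enal
Product: 8 (2E,6R,8R,9Z)-10-iodo-6,8-dimethylundeca-2,9-dienal
Conditions: second-generation Hoveyda–Grubbs catalyst (5 mol %), CH2Cl2, 40 °C
Reagents that add atoms: none
Why: Olefin cross-metathesis of the isopropylidene terminus with crotonaldehyde (2-methylbut-2-ene is lost) should give the E-enal, the hindered iodoalkene staying inert.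

Step 6
Reactants: 8 (2E,6R,8R,9Z)-10-iodo-6,8-dimethylundeca-2,9-dienal
Product: 9 (6R,8R,9Z)-10-iodo-6,8-dimethylundec-9-enal
Conditions: Hantzsch ester, dibenzylammonium trifluoroacetate (10 mol %), THF, 23 °C
Reagents that add atoms: none
Why: Iminium-catalysed transfer hydrogenation (conjugate reduction) reduces only the enal C=C and spares the aldehyde and the alkenyl iodide.

Step 7
Reactants: 9 (6R,8R,9Z)-10-iodo-6,8-dimethylundec-9-enal; 10 dimethyl 2-bromopropanedioate
Product: 11 dimethyl 2-[(2R,6R,8R,9Z)-10-iodo-6,8-dimethyl-1-oxoundec-9-en-2-yl]propanedioate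
Conditions: Ru(bpy)3Cl2 (0.5 mol %), (2R,5S)-2-tert-butyl-3,5-dimethylimidazolidin-4-one·CF3SO3H (20 mol %), 2,6-lutidine, DMF, 23 °C, visible light
Reagents that add atoms: none
Why: Enamine/photoredox α-alkylation of an aldehyde; the malonyl radical from 10 adds to the chiral enamine on the face left open by the tert-butyl group, and this catalyst enantiomer is chosen so that the new centre should be 2R.

Step 8
Reactants: 12 (4R)-4-methyloxolan-2-one
Product: 14 2-(trimethylsilyl)ethyl (3S)-2,4-dibromo-3-methylbutanoate, via dibromo acyl bromide 13 (not isolated)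
Conditions: PBr3, Br2, 110 °C; then Me3SiCH2CH2OH, pyridine, CH2Cl2, 0 °C
Reagents that add atoms: bromine, BrBr; phosphorus tribromide, BrP(Br)Br; 2-(trimethylsilyl)ethanol, C[Si](C)(C)CCO
Why: Hell–Volhard–Zelinsky-type ring-opening bromination of the γ-lactone gives the 2,4-dibromo acyl bromide, which is trapped as the silylethyl ester; the C3 stereocentre is not enolisable and C2 is made planar later.

Step 9
Reactants: 14 2-(trimethylsilyl)ethyl (3S)-2,4-dibromo-3-methylbutanoate
Product: 15 [(2R)-3-bromo-2-methyl-1-{[2-(trimethylsilyl)ethoxy]carbonyl}propyl]triphenylphosphonium bromide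
Conditions: PPh3, MeCN, 70 °C
Reagents that add atoms: triphenylphosphine, c1ccc(cc1)P(c1ccccc1)c1ccccc1
Why: SN2 quaternisation of the phosphine at the activated α-bromo ester carbon, which should outpace attack at the β-branched primary bromide.

Step 10
Reactants: 15 [(2R)-3-bromo-2-methyl-1-{[2-(trimethylsilyl)ethoxy]carbonyl}propyl]triphenylphosphonium bromide
Product: 17 [(2S)-2-methyl-1-{[2-(trimethylsilyl)ethoxy]carbonyl}cyclopropyl]triphenylphosphonium tetrafluoroborate, via ester-stabilised ylide 16 (not isolated)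
Conditions: K2CO3, CH2Cl2–H2O, 23 °C; toluene, 90 °C; then NaBF4, H2O
Reagents that add atoms: sodium tetrafluoroborate, [Na+].F[B-](F)(F)F
Why: Deprotonation gives the ester-stabilised ylide, whose 3-exo-tet C-alkylation by the primary bromide closes the cyclopropane (the construction used for the parent 1-alkoxycarbonylcyclopropylphosphonium salts), and anion exchange gives the non-nucleophilic tetrafluoroborate; the methyl-bearing centre is untouched.

Step 11
Reactants: 11 dimethyl 2-[(2R,6R,8R,9Z)-10-iodo-6,8-dimethyl-1-oxoundec-9-en-2-yl]propanedioate; 17 [(2S)-2-methyl-1-{[2-(trimethylsilyl)ethoxy]carbonyl}cyclopropyl]triphenylphosphonium tetrafluoroborate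
Product: 19 1,1-dimethyl 4-[2-(trimethylsilyl)ethyl] (2S,5S)-2-[(4R,6R,7Z)-8-iodo-4,6-dimethylnon-7-en-1-yl]-5-methylcyclohex-3-ene-1,1,4-tricarboxylate, via ring-opened phosphorus ylide 18 (not isolated)
Conditions: NaH (1.05 equiv), THF, 0 °C; then 17, HMPA, 23 °C to 50 °C
Reagents that add atoms: none
Why: The sodium malonate of 11 attacks the unsubstituted CH2 of the activated cyclopropane of 17 in an SN2-type homoconjugate addition, which breaks the ring bond to the phosphorus-bearing carbon, forms the bond from the ring CH2 to the future spiro carbon and sets free the ester-stabilised ylide 18. This ylide then undergoes intramolecular Wittig olefination with the aldehyde two atoms away, which forms the ring C=C and closes the cyclohexene (6-exo-trig attack on the C=O, then loss of Ph3PO). The closest known reaction type is the cyclopropylphosphonium annulation of β-dicarbonyl enolates (homoconjugate addition followed by intramolecular Wittig reaction), here extended by one atom to a six-membered ring. No stereocentre is created: the malonate carbon is not stereogenic, C2 comes from step 7, C5 comes from lactone 12, and the alkene geometry is dictated by the ring. The step needs ring opening at CH2 and not at the methyl-bearing carbon, which the bulky tertiary nucleophile and the crowding at the methyl-bearing carbon should secure; it also needs the α-formyl centre to survive, which full conversion of 11 into its malonate anion by one equivalent of NaH should secure, since a second deprotonation next to the anion is disfavoured.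

Step 12
Reactants: 19 1,1-dimethyl 4-[2-(trimethylsilyl)ethyl] (2S,5S)-2-[(4R,6R,7Z)-8-iodo-4,6-dimethylnon-7-en-1-yl]-5-methylcyclohex-3-ene-1,1,4-tricarboxylate
Product: 20 1-methyl 4-[2-(trimethylsilyl)ethyl] (2S,5S)-2-[(4R,6R,7Z)-8-iodo-4,6-dimethylnon-7-en-1-yl]-5-methylcyclohex-3-ene-1,4-dicarboxylate
Conditions: LiCl, H2O, DMSO, 150 °C
Reagents that add atoms: none
Why: Krapcho dealkoxycarbonylation removes one ester of the geminal diester only (demethylation by chloride, then loss of CO2) and leaves the enoate ester; both C1 epimers converge in step 13.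

Step 13
Reactants: 20 1-methyl 4-[2-(trimethylsilyl)ethyl] (2S,5S)-2-[(4R,6R,7Z)-8-iodo-4,6-dimethylnon-7-en-1-yl]-5-methylcyclohex-3-ene-1,4-dicarboxylate
Product: 21 1-methyl 4-[2-(trimethylsilyl)ethyl] (1S,2S,5S)-1-hydroxy-2-[(4R,6R,7Z)-8-iodo-4,6-dimethylnon-7-en-1-yl]-5-methylcyclohex-3-ene-1,4-dicarboxylate
Conditions: KHMDS, THF, −78 °C; then 2-(benzenesulfonyl)-3-phenyloxaziridine, −78 °C
Reagents that add atoms: 2-(benzenesulfonyl)-3-phenyloxaziridine, O=S(=O)(c1ccccc1)N1OC1c1ccccc1
Why: Enolate hydroxylation with the Davis oxaziridine; the oxidant approaches the ester enolate on the face opposite to the C2 side chain and the C5 methyl group (both on one face), which should give the 1S tertiary alcohol with the ester cis to the chain.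

Step 14
Reactants: 21 1-methyl 4-[2-(trimethylsilyl)ethyl] (1S,2S,5S)-1-hydroxy-2-[(4R,6R,7Z)-8-iodo-4,6-dimethylnon-7-en-1-yl]-5-methylcyclohex-3-ene-1,4-dicarboxylate
Product: 22 (2Z,4R,6R)-9-[(1S,4S,6S)-6-hydroxy-6-(methoxycarbonyl)-4-methyl-3-{[2-(trimethylsilyl)ethoxy]carbonyl}cyclohex-2-en-1-yl]-2,4,6-trimethylnon-2-enoic acid
Conditions: Pd(OAc)2 (5 mol %), PPh3, CO (1 atm), KOAc, DMF–H2O, 50 °C
Reagents that add atoms: carbon monoxide, [C-]#[O+]; water, O
Why: Palladium-catalysed hydroxycarbonylation of the alkenyl iodide (oxidative addition to zerovalent palladium, CO insertion, hydrolysis of the acylpalladium) proceeds with retention of the Z geometry, and the hindered tertiary alcohol should not compete with water.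

Step 15
Reactants: 22 (2Z,4R,6R)-9-[(1S,4S,6S)-6-hydroxy-6-(methoxycarbonyl)-4-methyl-3-{[2-(trimethylsilyl)ethoxy]carbonyl}cyclohex-2-en-1-yl]-2,4,6-trimethylnon-2-enoic acid; 23 2,2-dimethyl-1,3-dioxane-4,6-dione
Product: 25 14-membered Z-configured β-keto macrolactone, via acyl Meldrum's acid 24 (not isolated)
Conditions: 1,1'-carbonyldiimidazole, THF, 23 °C; 23, 40 °C; then toluene, 110 °C, 0.001 M
Reagents that add atoms: none
Why: The acyl imidazolide C-acylates Meldrum's acid, and thermolysis of the acyl Meldrum's acid gives an acylketene (loss of acetone and CO2) that is captured by the tertiary hydroxyl at high dilution to close the 14-membered β-keto lactone, the cis alkene pre-organising the chain.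

Step 16
Reactants: 25 14-membered Z-configured β-keto macrolactone
Product: 27 target, via macrocyclic silylethyl ester 26 (not isolated)
Conditions: Bu4NF (5 equiv), THF, 0 °C to 23 °C; then 1 M HCl
Reagents that add atoms: none
Why: Fluoride-mediated Dieckmann (Lacey–Dieckmann) cyclisation: the 1,3-dicarbonyl carbanion attacks the neighbouring methyl ester in a 5-exo-trig acyl substitution, which forms the tetronate ring and the 13-membered carbocycle and gives the silylethyl ester 26, and excess fluoride then removes the silylethyl ester by β-elimination; no stereocentre is affected.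

Compound list

1 | (R)-citronellal, (3R)-3,7-dimethyloct-6-enal | O=CC[C@H](C)CCC=C(C)C | starting material
2 | (4R)-4,8-dimethylnona-1,7-diene | C=CC[C@H](C)CCC=C(C)C | intermediate
3 | dimethyl[(2R,4R)-2,4,8-trimethylnon-7-en-1-yl]alumane | C[Al](C)C[C@H](C)C[C@H](C)CCC=C(C)C | intermediate
4 | (2R,4R)-2,4,8-trimethylnon-7-en-1-ol | OC[C@H](C)C[C@H](C)CCC=C(C)C | intermediate
5 | (2R,4R)-2,4,8-trimethylnon-7-enal | O=C[C@H](C)C[C@H](C)CCC=C(C)C | intermediate
6 | (2Z,4R,6R)-2-iodo-4,6,10-trimethylundeca-2,9-diene | C/C(I)=C/[C@H](C)C[C@H](C)CCC=C(C)C | intermediate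
7 | (2E)-but-2-enal (crotonaldehyde) | C/C=C/C=O | starting material
8 | (2E,6R,8R,9Z)-10-iodo-6,8-dimethylundeca-2,9-dienal | C/C(I)=C/[C@H](C)C[C@H](C)CC/C=C/C=O | intermediate
9 | (6R,8R,9Z)-10-iodo-6,8-dimethylundec-9-enal | C/C(I)=C/[C@H](C)C[C@H](C)CCCCC=O | intermediate
10 | dimethyl 2-bromopropanedioate (dimethyl bromomalonate) | COC(=O)C(Br)C(=O)OC | starting material
11 | dimethyl 2-[(2R,6R,8R,9Z)-10-iodo-6,8-dimethyl-1-oxoundec-9-en-2-yl]propanedioate | C/C(I)=C/[C@H](C)C[C@H](C)CCC[C@@H](C=O)C(C(=O)OC)C(=O)OC | intermediate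
12 | (4R)-4-methyloxolan-2-one ((R)-β-methyl-γ-butyrolactone) | O=C1C[C@@H](C)CO1 | starting material
13 | (3S)-2,4-dibromo-3-methylbutanoyl bromide (both C2 epimers) | C[C@@H](CBr)C(Br)C(Br)=O | intermediate
14 | 2-(trimethylsilyl)ethyl (3S)-2,4-dibromo-3-methylbutanoate (both C2 epimers) | C[C@@H](CBr)C(Br)C(=O)OCC[Si](C)(C)C | intermediate
15 | [(2R)-3-bromo-2-methyl-1-{[2-(trimethylsilyl)ethoxy]carbonyl}propyl]triphenylphosphonium bromide (both C1 epimers) | C[C@@H](CBr)C(C(=O)OCC[Si](C)(C)C)[P+](c1ccccc1)(c1ccccc1)c1ccccc1.[Br-] | intermediate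
16 | 2-(trimethylsilyl)ethyl (3R)-4-bromo-3-methyl-2-(triphenyl-λ5-phosphanylidene)butanoate | C[C@@H](CBr)C(C(=O)OCC[Si](C)(C)C)=P(c1ccccc1)(c1ccccc1)c1ccccc1 | intermediate
17 | [(2S)-2-methyl-1-{[2-(trimethylsilyl)ethoxy]carbonyl}cyclopropyl]triphenylphosphonium tetrafluoroborate (both C1 epimers) | C[C@H]1CC1(C(=O)OCC[Si](C)(C)C)[P+](c1ccccc1)(c1ccccc1)c1ccccc1.F[B-](F)(F)F | intermediate
18 | ring-opened ylide: the malonate carbon of 11 bonded to the former ring CH2 of 17, giving a CH2–CH(CH3)–C(=PPh3)–CO2CH2CH2SiMe3 arm next to the untouched α-formyl centre | C/C(I)=C/[C@H](C)C[C@H](C)CCC[C@@H](C=O)C(C(=O)OC)(C(=O)OC)C[C@H](C)C(C(=O)OCC[Si](C)(C)C)=P(c1ccccc1)(c1ccccc1)c1ccccc1 | intermediate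
19 | 1,1-dimethyl 4-[2-(trimethylsilyl)ethyl] (2S,5S)-2-[(4R,6R,7Z)-8-iodo-4,6-dimethylnon-7-en-1-yl]-5-methylcyclohex-3-ene-1,1,4-tricarboxylate (side chain and ring methyl cis) | C/C(I)=C/[C@H](C)C[C@H](C)CCC[C@H]1C=C(C(=O)OCC[Si](C)(C)C)[C@@H](C)CC1(C(=O)OC)C(=O)OC | intermediate
20 | 1-methyl 4-[2-(trimethylsilyl)ethyl] (2S,5S)-2-[(4R,6R,7Z)-8-iodo-4,6-dimethylnon-7-en-1-yl]-5-methylcyclohex-3-ene-1,4-dicarboxylate (both C1 epimers) | C/C(I)=C/[C@H](C)C[C@H](C)CCC[C@H]1C=C(C(=O)OCC[Si](C)(C)C)[C@@H](C)CC1C(=O)OC | intermediate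
21 | 1-methyl 4-[2-(trimethylsilyl)ethyl] (1S,2S,5S)-1-hydroxy-2-[(4R,6R,7Z)-8-iodo-4,6-dimethylnon-7-en-1-yl]-5-methylcyclohex-3-ene-1,4-dicarboxylate (hydroxyl trans to side chain and to ring methyl) | C/C(I)=C/[C@H](C)C[C@H](C)CCC[C@H]1C=C(C(=O)OCC[Si](C)(C)C)[C@@H](C)C[C@@]1(O)C(=O)OC | intermediate
22 | (2Z,4R,6R)-9-[(1S,4S,6S)-6-hydroxy-6-(methoxycarbonyl)-4-methyl-3-{[2-(trimethylsilyl)ethoxy]carbonyl}cyclohex-2-en-1-yl]-2,4,6-trimethylnon-2-enoic acid | C/C(C(=O)O)=C/[C@H](C)C[C@H](C)CCC[C@H]1C=C(C(=O)OCC[Si](C)(C)C)[C@@H](C)C[C@@]1(O)C(=O)OC | intermediate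
23 | 2,2-dimethyl-1,3-dioxane-4,6-dione (Meldrum's acid) | CC1(C)OC(=O)CC(=O)O1 | starting material
24 | acyl Meldrum's acid: 22 with its carboxyl carbon bonded to C5 of 2,2-dimethyl-1,3-dioxane-4,6-dione; Z alkene and all stereocentres as in 22 | C/C(C(=O)C1C(=O)OC(C)(C)OC1=O)=C/[C@H](C)C[C@H](C)CCC[C@H]1C=C(C(=O)OCC[Si](C)(C)C)[C@@H](C)C[C@@]1(O)C(=O)OC | intermediate
25 | 14-membered β-keto macrolactone: the tertiary oxygen of 21 acylated by the chain as O–CO–CH2–CO–C(CH3)=CH (Z, ring-cis); methyl ester and silylethyl ester unchanged; all stereocentres as in 21 | CC1=C/[C@H](C)C[C@H](C)CCC[C@H]2C=C(C(=O)OCC[Si](C)(C)C)[C@@H](C)C[C@]2(C(=O)OC)OC(=O)CC\1=O | intermediate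
26 | 2-(trimethylsilyl)ethyl ester of the target (spiro 3-acyltetronic acid with the 13-membered carbocycle closed) | CC1=C/[C@H](C)C[C@H](C)CCC[C@H]2C=C(C(=O)OCC[Si](C)(C)C)[C@@H](C)C[C@]23OC(=O)\C(=C\1O)C3=O | intermediate
27 | target | CC1=C/[C@H](C)C[C@H](C)CCC[C@H]2C=C(C(=O)O)[C@@H](C)C[C@]23OC(=O)\C(=C\1O)C3=O | target

Total step count: 16. Longest linear sequence: 13 steps (steps 1 to 7 and 11 to 16, from 1); the branch from 12 (steps 8 to 10) joins at step 11.

Steps most likely to fail

Step 11. The malonate may open the cyclopropane at the methyl-bearing carbon, or so slowly that the aldehyde is lost to aldol pathways or its α-centre epimerises. The fallback makes the two bonds one after the other; it sets out from 11 and from phosphonium bromide 15 and comes back at 19. The ylide 16 is released from 15 at 23 °C (K2CO3, CH2Cl2–H2O, no heating, so that cyclopropane closure stays slow) and is intercepted by aldehyde 11 in an intermolecular Wittig reaction, which should give 2-(trimethylsilyl)ethyl (2E,4S,8R,10R,11Z)-2-[(2R)-1-bromopropan-2-yl]-4-(1,3-dimethoxy-1,3-dioxopropan-2-yl)-12-iodo-8,10-dimethyltrideca-2,11-dienoate F1. Cs2CO3 and NaI in DMF at 50 °C then effect the 6-exo-tet alkylation of the malonate by the primary bromide and give 19.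

Step 15. The hindered tertiary hydroxyl may capture the acylketene too slowly, so that the ketene dimerises. The fallback builds the tetronate first and closes the macrocycle by C-acylation of it; it sets out from 21 and comes back at 26. Acetylation of the tertiary alcohol (Ac2O, Sc(OTf)3) gives 1-methyl 4-[2-(trimethylsilyl)ethyl] (1S,2S,5S)-1-acetoxy-2-[(4R,6R,7Z)-8-iodo-4,6-dimethylnon-7-en-1-yl]-5-methylcyclohex-3-ene-1,4-dicarboxylate F2. Dieckmann cyclisation with LiHMDS gives 2-(trimethylsilyl)ethyl (5S,6S,9S)-4-hydroxy-6-[(4R,6R,7Z)-8-iodo-4,6-dimethylnon-7-en-1-yl]-9-methyl-2-oxo-1-oxaspiro[4.5]deca-3,7-diene-8-carboxylate F3. Hydroxycarbonylation under the conditions of step 14 gives the corresponding (2Z)-2,4,6-trimethylnon-2-enoic acid bearing the spiro tetronic acid F4. DCC and DMAP at high dilution then O-acylate the tetronic acid and shift the acyl group to its C3 (the known 3-acylation of tetronic acids), giving 26, which the fluoride of step 16 converts into 27.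

Step 2. Facial selectivity of the carboalumination may be poor on a substrate that already carries a stereocentre, giving 2,4-syn and 2,4-anti alcohols that are hard to separate. The fallback sets the C2 centre by copper-catalysed conjugate addition; it sets out from 1 and comes back at 5, replacing steps 1 to 3. Henry reaction of 1 with nitromethane gives (4R)-4,8-dimethyl-1-nitronon-7-en-2-ol F5, and dehydration (MsCl, Et3N) gives (1E,4R)-4,8-dimethyl-1-nitronona-1,7-diene F6. Cu(OTf)2 with a chiral BINOL-based phosphoramidite ligand catalyses the addition of Me3Al to give (2R,4R)-2,4,8-trimethyl-1-nitronon-7-ene F7. A Nef reaction (NaOMe, then buffered TiCl3) gives aldehyde 5.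

Further compounds
F1 | step 11 | 2-(trimethylsilyl)ethyl (2E,4S,8R,10R,11Z)-2-[(2R)-1-bromopropan-2-yl]-4-(1,3-dimethoxy-1,3-dioxopropan-2-yl)-12-iodo-8,10-dimethyltrideca-2,11-dienoate | C/C(I)=C/[C@H](C)C[C@H](C)CCC[C@@H](/C=C(\[C@@H](C)CBr)C(=O)OCC[Si](C)(C)C)C(C(=O)OC)C(=O)OC
F2 | step 15 | 1-methyl 4-[2-(trimethylsilyl)ethyl] (1S,2S,5S)-1-acetoxy-2-[(4R,6R,7Z)-8-iodo-4,6-dimethylnon-7-en-1-yl]-5-methylcyclohex-3-ene-1,4-dicarboxylate | C/C(I)=C/[C@H](C)C[C@H](C)CCC[C@H]1C=C(C(=O)OCC[Si](C)(C)C)[C@@H](C)C[C@@]1(OC(C)=O)C(=O)OC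
F3 | step 15 | 2-(trimethylsilyl)ethyl (5S,6S,9S)-4-hydroxy-6-[(4R,6R,7Z)-8-iodo-4,6-dimethylnon-7-en-1-yl]-9-methyl-2-oxo-1-oxaspiro[4.5]deca-3,7-diene-8-carboxylate | C/C(I)=C/[C@H](C)C[C@H](C)CCC[C@H]1C=C(C(=O)OCC[Si](C)(C)C)[C@@H](C)C[C@]12OC(=O)C=C2O
F4 | step 15 | (2Z,4R,6R)-9-[(5S,6S,9S)-4-hydroxy-9-methyl-2-oxo-8-{[2-(trimethylsilyl)ethoxy]carbonyl}-1-oxaspiro[4.5]deca-3,7-dien-6-yl]-2,4,6-trimethylnon-2-enoic acid | C/C(C(=O)O)=C/[C@H](C)C[C@H](C)CCC[C@H]1C=C(C(=O)OCC[Si](C)(C)C)[C@@H](C)C[C@]12OC(=O)C=C2O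
F5 | step 2 | (4R)-4,8-dimethyl-1-nitronon-7-en-2-ol (both C2 epimers) | [O-][N+](=O)CC(O)C[C@H](C)CCC=C(C)C
F6 | step 2 | (1E,4R)-4,8-dimethyl-1-nitronona-1,7-diene | [O-][N+](=O)/C=C/C[C@H](C)CCC=C(C)C
F7 | step 2 | (2R,4R)-2,4,8-trimethyl-1-nitronon-7-ene | [O-][N+](=O)C[C@H](C)C[C@H](C)CCC=C(C)C
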